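The readings of the amber run average 28.4% of the substrate charged, and those of the blue run, with less partner, average 9.40%.

| setting | blue | amber | flask |
|---|---|---|---|
| substrate | 0.12 M | 0.12 M | 0.12 M |
| partner | 0.066 M | 0.26 M | 0.132 M |
| remark | run made earlier | run made earlier |  |
| time |  |  | 20 h |

| run | time / h | target / % |
|---|---|---|
| blue | 0.250 | 10 |
| blue | 0.833 | 12 |
| blue | 2.50 | 8 |
| blue | 8.00 | 9 |
| blue | 25.0 | 8 |
| amber | 0.250 | 28 |
| amber | 0.833 | 29 |
| amber | 2.50 | 28 |
| amber | 8.00 | 29 |
| amber | 25.0 | 28 |

(standard deviation of a reading: 1.5 percentage points)

- time, not beyond 20 h, at which the flask holds most target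
- the amount of target, in percent of the substrate charged, at that time



From these levels I carry one quantity, the plateau constant K, which is target divided by the product of the substrate charge not read as target and the partner charge not read as target, all in M (an apparent equilibrium constant). Blue gives 1.90 L mol⁻¹ and amber 1.76 L mol⁻¹, so I take 1.83 L mol⁻¹. I draw the flask's curve from zero. The amber readings are level within their scatter from 0.250 h, and after 3 half-lives a share of 12.5% would still be missing, which is 3.5 percentage points in amber against a scatter of 1.5 points, so my rough estimate of the rise half-life is 0.0833 h. The knee therefore comes near the first reading, and K puts the level at 0.0203 M of target, or 16.9%. The first two blue readings stand on average 2.7 points above its last three, while the same difference in amber is 0.17 points. On that hint I place the flask's most target a little above the level, between 0.250 h and 0.833 h.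

The forecast says 17% at 20 h, with the words “The best time is poorly defined because the plateau is flat”.

The flask gives 18.8% at 0.430 h.

    open intermediate + second intermediate ⇌ target (K = 2.70 L mol⁻¹, k = 0.0160 L mol⁻¹ s⁻¹)
    substrate → open intermediate (k = 0.00330 s⁻¹)
    partner → second intermediate (k = 0.00280 s⁻¹)
    target ⇌ isomer of the product (K = 0.850, k = 4.90 × 10⁻⁴ s⁻¹)

From that peak the flask goes to 17.3% target at 2.00 h, while isomer of the product grows from 7.16% to 14.5%, and the relaxation half-life of that pair by its own step alone, both ways together, is 0.181 h, short against the 20 h allowed. At 20.0 h the flask holds 17.2%, where K gave 16.9%. For the neighbour flask, charged with 0.053 M of partner, the same K gives 7.45%; that neighbour peaks at 8.60% and holds 8.06% target at 20.0 h.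

All runs are calculated with constants of no real substance.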